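**Strategy.** Everything rests on splitting the benzene ring into a four-carbon and a two-carbon fragment. The ring of the target carries oxygen on C1 and C3 and the benzylic side-chain carbon on C5. Exactly this meta,meta arrangement results when a 3-substituted cyclobut-2-enone is heated with an alkoxyacetylene. The two alkyne carbons are spliced between the carbonyl carbon and the vinylic CH of the four-membered ring, and the arene closes with all three substituents in place and no blocking groups. The precursor is a cyclobutenone whose C3 holds the C23 chain, the future ketone being masked as a silyl-protected secondary carbinol. A propargylation and a dichloroketene cycloaddition build it; four routine steps finish.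

Key step: step 6

Assumption: the target has no stereocentre, so the achiral structure itself satisfies the request for a single enantiomer; the carbinol centre carried from step 2 to step 8 is racemic and is erased in step 9.

**Step 1**
Reactants: 1 docosan-1-ol
Product: 2 docosanal
Conditions: TEMPO (cat.), PhI(OAc)2, CH2Cl2, 25–35 °C
Reagents that add atoms: none
Why: TEMPO/hypervalent-iodine oxidation of a primary alcohol should stop at the aldehyde in anhydrous dichloromethane and avoids cryogenic conditions under which the waxy C22 alcohol would precipitate.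

**Step 2**
Reactants: 2 docosanal; 3 propargyl bromide
Product: 5 pentacos-1-yn-4-ol (racemic), via allenylzinc bromide 4 (not isolated)
Conditions: Zn dust (activated), THF, 0 °C → rt; then 1 M HCl
Reagents that add atoms: none
Why: Zinc-mediated Barbier propargylation, in which zinc inserts into the C–Br bond and the resulting allenylzinc 4 adds to the aldehyde by an SE2′ pathway to give the homopropargylic rather than the allenic alcohol; the new carbinol centre forms racemic, which is harmless because it is oxidised later.

**Step 3**
Reactants: 5 pentacos-1-yn-4-ol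
Product: 6 tert-butyldimethyl(pentacos-1-yn-4-yloxy)silane (racemic)
Conditions: TBSCl, imidazole, DMF–CH2Cl2, rt
Reagents that add atoms: tert-butyldimethylsilyl chloride, CC(C)(C)[Si](C)(C)Cl
Why: Imidazole-promoted silylation of a secondary alcohol masks the hydroxyl against acylation by dichloroketene with a group that should tolerate zinc, buffered acetic acid and neutral thermolysis.

**Step 4**
Reactants: 6 tert-butyldimethyl(pentacos-1-yn-4-yloxy)silane; 7 trichloroacetyl chloride
Product: 9 4,4-dichloro-3-[2-(tert-butyldimethylsilyloxy)tricosyl]cyclobut-2-en-1-one (racemic), via dichloroketene 8 (not isolated)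
Conditions: Zn–Cu couple, Et2O–DME, rt, slow addition of 7
Reagents that add atoms: none
Why: Ketene–alkyne [2+2] cycloaddition in which zinc dehalogenation of 7 gives dichloroketene 8, whose carbonyl carbon bonds to the terminal alkyne carbon so that the chain sits on C3 of the cyclobutenone; DME complexes zinc chloride to spare the silyl ether, and any 1,3-chlorine-shift isomer converges on the same product in step 5.

**Step 5**
Reactants: 9 4,4-dichloro-3-[2-(tert-butyldimethylsilyloxy)tricosyl]cyclobut-2-en-1-one
Product: 10 3-[2-(tert-butyldimethylsilyloxy)tricosyl]cyclobut-2-en-1-one (racemic)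
Conditions: Zn dust, AcOH, TMEDA, EtOH–THF, 0 °C → rt
Reagents that add atoms: none
Why: Reductive dehalogenation of an α,α-dichloro ketone by zinc in amine-buffered acetic acid is the standard follow-up to dichloroketene cycloadditions and should leave the strained enone and the silyl ether intact.

**Step 6**
Reactants: 10 3-[2-(tert-butyldimethylsilyloxy)tricosyl]cyclobut-2-en-1-one; 11 ethoxyacetylene
Product: 16 3-ethoxy-5-[2-(tert-butyldimethylsilyloxy)tricosyl]phenol (racemic), via vinylketene 12 (not isolated), via 4-vinylcyclobutenone 13 (not isolated), via dienylketene 14 (not isolated), via cyclohexadienone 15 (not isolated)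
Conditions: 11 (2 equiv), toluene, 80 °C, sealed tube, degassed
Reagents that add atoms: none
Why: Heating opens 10 by 4π electrocyclic cleavage of the C(=O)–CH2 bond to vinylketene 12, whose C=C adds [2+2] to the ynol ether to give 13; a second 4π opening gives dienylketene 14, 6π electrocyclisation gives 15, and tautomerisation gives phenol 16. The closest known reaction type is the Danheiser benzannulation of cyclobutenones with alkoxyacetylenes, which gives 3-alkoxy-5-alkylphenols. The six-membered ring is closed by the 6π electrocyclisation between the ketene carbon and the terminal methylene (C1–C6), after the two new skeletal bonds C1–C2 and C3–C4 have been made in the ketene–alkyne cycloaddition. No stereocentre is created in the product, the remote racemic silyloxy carbinol is untouched, and the transient ring stereocentre of 13 disappears on ring opening. The step needs regiocontrol in the [2+2] event, and the polarised ynol ether secures it: its nucleophilic unsubstituted carbon attacks the electrophilic ketene carbonyl carbon, so ethoxy ends up meta to the new hydroxyl and the cyclobutenone C3 chain ends up meta to both oxygens. The medium is neutral, so the silyl ether should survive, and the excess of alkyne should limit acylation of the product phenol by the vinylketene.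

**Step 7**
Reactants: 16 3-ethoxy-5-[2-(tert-butyldimethylsilyloxy)tricosyl]phenol
Product: 17 1,3-diethoxy-5-[2-(tert-butyldimethylsilyloxy)tricosyl]benzene (racemic)
Conditions: EtI, K2CO3, DMF, 50 °C
Reagents that add atoms: ethyl iodide, CCI
Why: Williamson etherification of the phenoxide caps the phenol against oxidation in step 9 and gives a symmetric diethyl ether, so one reagent removes both groups at the end without the benzyl cations a benzyl cap would release.

**Step 8**
Reactants: 17 1,3-diethoxy-5-[2-(tert-butyldimethylsilyloxy)tricosyl]benzene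
Product: 18 1-(3,5-diethoxyphenyl)tricosan-2-ol (racemic)
Conditions: TBAF, THF, rt; then H2O
Reagents that add atoms: none
Why: Fluoride-driven cleavage of the Si–O bond should free the secondary alcohol without touching the aryl ethers.

**Step 9**
Reactants: 18 1-(3,5-diethoxyphenyl)tricosan-2-ol
Product: 19 1-(3,5-diethoxyphenyl)tricosan-2-one
Conditions: Dess–Martin periodinane (1.2 equiv), CH2Cl2, 0 °C → rt
Reagents that add atoms: none
Why: Dess–Martin oxidation of a secondary alcohol under near-neutral conditions should give the benzyl ketone and removes the only stereocentre, the capped arene being inert to a slight excess of the iodine(V) reagent.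

**Step 10**
Reactants: 19 1-(3,5-diethoxyphenyl)tricosan-2-one
Product: 20 5-(2-oxotricosyl)resorcinol [1-(3,5-dihydroxyphenyl)tricosan-2-one]
Conditions: BBr3 (excess), CH2Cl2, −78 °C → rt; then H2O, 0 °C
Reagents that add atoms: none
Why: Lewis-acid ether cleavage in which BBr3 coordinates each aryl ether oxygen and bromide removes the ethyl group by SN2, the aryloxyboranes being hydrolysed on work-up; aliphatic ketones tolerate these conditions and no other cleavable group remains.

**Compound list**

1 | docosan-1-ol | CCCCCCCCCCCCCCCCCCCCCCO | starting material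
2 | docosanal | CCCCCCCCCCCCCCCCCCCCCC=O | intermediate
3 | propargyl bromide (3-bromoprop-1-yne) | C#CCBr | starting material
4 | allenylzinc bromide (propa-1,2-dienylzinc bromide; formed in the flask) | C=C=C[Zn]Br | intermediate
5 | pentacos-1-yn-4-ol (racemic) | C#CCC(O)CCCCCCCCCCCCCCCCCCCCC | intermediate
6 | tert-butyldimethyl(pentacos-1-yn-4-yloxy)silane (racemic) | C#CCC(CCCCCCCCCCCCCCCCCCCCC)O[Si](C)(C)C(C)(C)C | intermediate
7 | trichloroacetyl chloride | O=C(Cl)C(Cl)(Cl)Cl | starting material
8 | dichloroketene (formed in the flask) | O=C=C(Cl)Cl | intermediate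
9 | 4,4-dichloro-3-[2-(tert-butyldimethylsilyloxy)tricosyl]cyclobut-2-en-1-one (racemic) | O=C1C=C(CC(CCCCCCCCCCCCCCCCCCCCC)O[Si](C)(C)C(C)(C)C)C1(Cl)Cl | intermediate
10 | 3-[2-(tert-butyldimethylsilyloxy)tricosyl]cyclobut-2-en-1-one (racemic; key-step precursor) | O=C1C=C(CC(CCCCCCCCCCCCCCCCCCCCC)O[Si](C)(C)C(C)(C)C)C1 | intermediate
11 | ethoxyacetylene | C#COCC | starting material
12 | vinylketene: 5-(tert-butyldimethylsilyloxy)-3-methylidenehexacos-1-en-1-one (racemic; formed in the flask) | O=C=CC(=C)CC(CCCCCCCCCCCCCCCCCCCCC)O[Si](C)(C)C(C)(C)C | intermediate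
13 | 4-vinylcyclobutenone: 3-ethoxy-4-[4-(tert-butyldimethylsilyloxy)pentacos-1-en-2-yl]cyclobut-2-en-1-one (diastereomer mixture; formed in the flask) | O=C1C=C(OCC)C1C(=C)CC(CCCCCCCCCCCCCCCCCCCCC)O[Si](C)(C)C(C)(C)C | intermediate
14 | dienylketene: (3E)-3-ethoxy-5-methylidene-7-(tert-butyldimethylsilyloxy)octacosa-1,3-dien-1-one (racemic; formed in the flask) | CCOC(/C=C=O)=C/C(=C)CC(CCCCCCCCCCCCCCCCCCCCC)O[Si](C)(C)C(C)(C)C | intermediate
15 | cyclohexadienone: 3-ethoxy-5-[2-(tert-butyldimethylsilyloxy)tricosyl]cyclohexa-2,4-dien-1-one (racemic; formed in the flask) | O=C1C=C(OCC)C=C(CC(CCCCCCCCCCCCCCCCCCCCC)O[Si](C)(C)C(C)(C)C)C1 | intermediate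
16 | 3-ethoxy-5-[2-(tert-butyldimethylsilyloxy)tricosyl]phenol (racemic; key-step product) | CCOc1cc(O)cc(CC(CCCCCCCCCCCCCCCCCCCCC)O[Si](C)(C)C(C)(C)C)c1 | intermediate
17 | 1,3-diethoxy-5-[2-(tert-butyldimethylsilyloxy)tricosyl]benzene (racemic) | CCOc1cc(OCC)cc(CC(CCCCCCCCCCCCCCCCCCCCC)O[Si](C)(C)C(C)(C)C)c1 | intermediate
18 | 1-(3,5-diethoxyphenyl)tricosan-2-ol (racemic) | CCOc1cc(OCC)cc(CC(O)CCCCCCCCCCCCCCCCCCCCC)c1 | intermediate
19 | 1-(3,5-diethoxyphenyl)tricosan-2-one | CCOc1cc(OCC)cc(CC(=O)CCCCCCCCCCCCCCCCCCCCC)c1 | intermediate
20 | 5-(2-oxotricosyl)resorcinol (achiral) | CCCCCCCCCCCCCCCCCCCCCC(=O)Cc1cc(O)cc(O)c1 | target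

**Totals**

Total step count: 10. Longest linear sequence: 10 steps (1 → 20); all other inputs are commercial.

**Steps most likely to fail**

Step 6 (key step). The vinylketene released on heating may acylate phenol already formed, or oligomerise, faster than the ynol ether captures it. The volatile, heat-sensitive alkyne may also be lost before the cascade is complete. The fallback gives up the ring synthesis and forms the aryl–CH2 bond classically; it sets out from docosanal 2 and returns to the route at target 20. Commercial 3,5-dimethoxybenzyl chloride and magnesium (THF, 0 °C, high dilution) give 3,5-dimethoxybenzylmagnesium chloride F1. Addition of F1 to 2 (then 1 M HCl) should give 1-(3,5-dimethoxyphenyl)tricosan-2-ol F2. Dess–Martin oxidation should give 1-(3,5-dimethoxyphenyl)tricosan-2-one F3, and BBr3 in CH2Cl2 should remove both methyl groups to deliver 20.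

Step 4. Cycloaddition of the electron-poor ketene to an unactivated terminal alkyne may be slow enough for ketene oligomerisation to take over. Zinc chloride formed alongside may also strip the silyl group. The fallback replaces the ketene by a keteniminium ion, so no chlorine has to be removed; it sets out from alkyne 6 and returns at cyclobutenone 10, bypassing 9 and step 5. N,N-Dimethylacetamide, Tf2O and 2,4,6-collidine in 1,2-dichloroethane generate N,N-dimethylketeniminium triflate F4. At reflux F4 should add [2+2] to 6 with the same regiochemistry to give N,N-dimethyl-3-[2-(tert-butyldimethylsilyloxy)tricosyl]cyclobut-2-en-1-iminium triflate F5. Hydrolysis with aqueous NaHCO3 should release 10.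

Step 10. The second ethyl ether is cleaved slowly, and during the long exposure the enolisable aryl ketone may self-condense or the freed electron-rich ring may be attacked under the strongly Lewis- and Brønsted-acidic conditions. The fallback ends with a neutral hydrogenolysis of benzyl ethers and uses no Lewis acid; it sets out from docosanal 2 and returns at target 20. Commercial 3,5-bis(benzyloxy)benzyl bromide and magnesium (THF–Et2O, 0 °C, high dilution) give 3,5-bis(benzyloxy)benzylmagnesium bromide F6. Addition of F6 to 2 (then 1 M HCl) should give 1-[3,5-bis(benzyloxy)phenyl]tricosan-2-ol F7. Dess–Martin oxidation should give 1-[3,5-bis(benzyloxy)phenyl]tricosan-2-one F8, and H2 over Pd/C in EtOAc–EtOH should remove both benzyl groups to give 20.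

**Further compounds**

F1 | step 6 | 3,5-dimethoxybenzylmagnesium chloride | COc1cc(C[Mg]Cl)cc(OC)c1
F2 | step 6 | 1-(3,5-dimethoxyphenyl)tricosan-2-ol (racemic) | COc1cc(OC)cc(CC(O)CCCCCCCCCCCCCCCCCCCCC)c1
F3 | step 6 | 1-(3,5-dimethoxyphenyl)tricosan-2-one | COc1cc(OC)cc(CC(=O)CCCCCCCCCCCCCCCCCCCCC)c1
F4 | step 4 | N,N-dimethylketeniminium triflate | C=C=[N+](C)C.[O-]S(=O)(=O)C(F)(F)F
F5 | step 4 | N,N-dimethyl-3-[2-(tert-butyldimethylsilyloxy)tricosyl]cyclobut-2-en-1-iminium triflate (racemic) | C[N+](C)=C1C=C(CC(CCCCCCCCCCCCCCCCCCCCC)O[Si](C)(C)C(C)(C)C)C1.[O-]S(=O)(=O)C(F)(F)F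
F6 | step 10 | 3,5-bis(benzyloxy)benzylmagnesium bromide | Br[Mg]Cc1cc(OCc2ccccc2)cc(OCc2ccccc2)c1
F7 | step 10 | 1-[3,5-bis(benzyloxy)phenyl]tricosan-2-ol (racemic) | OC(Cc1cc(OCc2ccccc2)cc(OCc2ccccc2)c1)CCCCCCCCCCCCCCCCCCCCC
F8 | step 10 | 1-[3,5-bis(benzyloxy)phenyl]tricosan-2-one | O=C(Cc1cc(OCc2ccccc2)cc(OCc2ccccc2)c1)CCCCCCCCCCCCCCCCCCCCC
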